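**Retrosynthetic overview**

1. The target is a diaryl ether joining C8 of coumarin A (the 7-methoxycoumarin half) to C8 of coumarin B (the 5,7-dihydroxycoumarin half). The last disconnection is the benzyl ether on O5 of coumarin B.
2. The pyranone of coumarin B (C4–C4a and O1–C2) comes from propiolate annulation of a mirror-symmetric 2-aryloxy-5-benzyloxyresorcinol, so only one regiochemistry is possible.
3. The pyranone of coumarin A comes from Wittig lactonisation of a salicylaldehyde, made from the salicylate ester.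
4. The strategy rests on benzene ring A (C4a, C5, C6, C7, C8, C8a of coumarin A), which carries O1 on C8a, the aryloxy oxygen on C8, methoxy on C7 and hydrogen on C5 and C6. It is built by [4+2] addition of a 2-aryloxy-1,3-dimethoxy-1-silyloxybutadiene to methyl propiolate with loss of methanol, and the crowded C8–O–aryl bond is made earlier by SN2 at the sp3 carbon of methyl 2-chloroacetoacetate.
5. Ring order: benzene ring B (bought, oxygenated by Dakin oxidation), then benzene ring A (step 7), then pyranone A (step 10), then pyranone B (step 12).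

Key step: step 7

Assumption: the target has no stereocentre. Enol ether 8 and ketene acetals 9 and 10 are drawn as the geometric isomers expected from the conditions; the other isomers would converge on arene 14, because these double bonds end up in aromatic ring A.

**Route**

Step 1
Reactants: 1 2,4,6-trihydroxybenzaldehyde
Product: 2 4-(benzyloxy)-2,6-dihydroxybenzaldehyde
Conditions: BnBr (1.0 equiv), NaHCO3 (1.5 equiv), DMF, 40 °C
Reagents that add atoms: benzyl bromide, BrCc1ccccc1
Why: Williamson etherification in which the 4-hydroxyl, the most acidic one and the only one not hydrogen-bonded to the formyl group, should be alkylated selectively by one equivalent of halide with a weak base.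

Step 2
Reactants: 2 4-(benzyloxy)-2,6-dihydroxybenzaldehyde
Product: 3 4-(benzyloxy)-2,6-bis(methoxymethoxy)benzaldehyde
Conditions: NaH (2.5 equiv), MOMCl (2.6 equiv), DMF, 0 °C to rt
Reagents that add atoms: chloromethyl methyl ether, COCCl
Why: Williamson-type O-alkylation of both phenoxides with the chloromethyl ether; full deprotonation with NaH breaks the chelation of the ortho hydroxyls to the aldehyde.

Step 3
Reactants: 3 4-(benzyloxy)-2,6-bis(methoxymethoxy)benzaldehyde
Product: 5 4-(benzyloxy)-2,6-bis(methoxymethoxy)phenol, via aryl formate 4 (not isolated)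
Conditions: mCPBA (1.3 equiv), CH2Cl2, 0 °C to rt; aq Na2SO3/NaHCO3 wash; then Et3N, MeOH, rt, Ar
Reagents that add atoms: 3-chloroperoxybenzoic acid (mCPBA), OOC(=O)c1cccc(Cl)c1
Why: Baeyer–Villiger (Dakin-type) oxidation in which the electron-rich trioxygenated aryl group migrates in preference to hydride to give formate 4, and amine-catalysed methanolysis then frees the phenol without acid, so the acetals are kept.

Step 4
Reactants: 5 4-(benzyloxy)-2,6-bis(methoxymethoxy)phenol; 6 methyl 2-chloro-3-oxobutanoate (racemic)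
Product: 7 methyl 2-[4-(benzyloxy)-2,6-bis(methoxymethoxy)phenoxy]-3-oxobutanoate (racemic)
Conditions: 6 (1.3 equiv), K2CO3 (2 equiv), acetone, reflux, Ar
Reagents that add atoms: methyl 2-chloro-3-oxobutanoate 6, COC(=O)C(Cl)C(C)=O
Why: SN2 O-alkylation (Williamson) of the phenoxide at the doubly carbonyl-activated sp3 C–Cl carbon, the standard way to 2-aryloxyacetoacetates, sets the hindered aryl–O–C bond without any aryl ether coupling.

Step 5
Reactants: 7 methyl 2-[4-(benzyloxy)-2,6-bis(methoxymethoxy)phenoxy]-3-oxobutanoate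
Product: 8 methyl (2Z)-2-[4-(benzyloxy)-2,6-bis(methoxymethoxy)phenoxy]-3-methoxybut-2-enoate
Conditions: Me2SO4 (1.5 equiv), Cs2CO3 (1.5 equiv), DMF, 0 °C to rt
Reagents that add atoms: dimethyl sulfate, COS(=O)(=O)OC
Why: O-alkylation of a β-keto ester enolate, favoured by the hard electrophile, the loosely bound cesium ion in DMF and the fully substituted aryloxy-bearing α-carbon; the open enolate should give the isomer with the methyl group cis to the ester.

Step 6
Reactants: 8 methyl (2Z)-2-[4-(benzyloxy)-2,6-bis(methoxymethoxy)phenoxy]-3-methoxybut-2-enoate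
Product: 10 {[(1E)-2-[4-(benzyloxy)-2,6-bis(methoxymethoxy)phenoxy]-1,3-dimethoxybuta-1,3-dien-1-yl]oxy}(trimethyl)silane, via lithium dienolate 9 (not isolated)
Conditions: LiN(iPr)2 (1.15 equiv), THF, −78 °C; then Me3SiCl (1.3 equiv), −78 to 0 °C; evaporate, pentane, filter under Ar; used crude
Reagents that add atoms: chlorotrimethylsilane, C[Si](C)(C)Cl
Why: Vinylogous (γ) deprotonation of the β-methoxy enoate, directed by ester coordination to the cis methyl group, then O-silylation of dienolate 9, as in the standard preparation of Brassard-type silyl ketene acetal dienes.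

Step 7
Reactants: 10 {[(1E)-2-[4-(benzyloxy)-2,6-bis(methoxymethoxy)phenoxy]-1,3-dimethoxybuta-1,3-dien-1-yl]oxy}(trimethyl)silane; 11 methyl propiolate
Product: 14 methyl 3-[4-(benzyloxy)-2,6-bis(methoxymethoxy)phenoxy]-2-hydroxy-4-methoxybenzoate, via cyclohexadiene adduct 12 (not isolated), via aryl silyl ether 13 (not isolated)
Conditions: 11 (3 equiv), toluene, 90 °C, sealed tube, Ar; then MeOH, K2CO3 (cat.), rt
Reagents that add atoms: methyl propiolate 11, C#CC(=O)OC
Why: A normal-electron-demand Diels–Alder reaction of a Brassard-type 1,1,3-trioxygenated diene with a propiolate, the established route to 4-methoxysalicylates (only the 2-aryloxy substituent is new), forms C5–C6 and C4a–C8a and closes benzene ring A as cyclohexa-1,4-diene 12 in one intermolecular six-membered [4+2] closure, concerted but asynchronous with the bond from the CH2 terminus leading. Ketal 12 then ionises at C8a with help from the silyloxy oxygen and loses methanol across C8a and C6 to give arene 13, and base-catalysed methanolysis cleaves the labile aryl silyl ether to phenol 14, which is held by a hydrogen bond to the ester. No stereocentre remains, since the only sp3 centre of 12 becomes aromatic. The selectivity needed is regiochemical, with the ester carbon next to the ketene acetal carbon: the unsubstituted diene terminus has the largest HOMO coefficient under the push of three oxygens and meets the propiolate β-carbon, which has the largest LUMO coefficient. The 2-substituent destabilises the s-trans conformer at least as much as the s-cis one, and the aryl ring of the ether can turn out of the diene plane, so the bulky group should slow but not block the addition. The acetals, the benzyl ether and the diaryl ether are inert to neutral heating and to K2CO3 in methanol.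

Step 8
Reactants: 14 methyl 3-[4-(benzyloxy)-2,6-bis(methoxymethoxy)phenoxy]-2-hydroxy-4-methoxybenzoate
Product: 15 6-[4-(benzyloxy)-2,6-bis(methoxymethoxy)phenoxy]-2-(hydroxymethyl)-5-methoxyphenol
Conditions: LiAlH4 (2.5 equiv), THF, 0 °C to rt; then H2O, aq potassium sodium tartrate (KNaC4H4O6); used directly
Reagents that add atoms: none
Why: Hydride reduction of the ester with LiAlH4 gives the salicyl alcohol; ethers and acetals are inert, and the neutral work-up avoids quinone methide formation from this electron-rich benzylic alcohol.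

Step 9
Reactants: 15 6-[4-(benzyloxy)-2,6-bis(methoxymethoxy)phenoxy]-2-(hydroxymethyl)-5-methoxyphenol
Product: 16 3-[4-(benzyloxy)-2,6-bis(methoxymethoxy)phenoxy]-2-hydroxy-4-methoxybenzaldehyde
Conditions: activated MnO2 (12 equiv), CH2Cl2, rt
Reagents that add atoms: none
Why: Chemoselective MnO2 oxidation of a benzylic alcohol stops at the aldehyde, which is stabilised by a hydrogen bond to the ortho phenol.

Step 10
Reactants: 16 3-[4-(benzyloxy)-2,6-bis(methoxymethoxy)phenoxy]-2-hydroxy-4-methoxybenzaldehyde; 17 ethyl (triphenylphosphoranylidene)acetate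
Product: 20 8-[4-(benzyloxy)-2,6-bis(methoxymethoxy)phenoxy]-7-methoxy-2H-chromen-2-one, via E-cinnamate 18 (not isolated), via Z-cinnamate 19 (not isolated)
Conditions: 17 (1.3 equiv), PhNEt2, reflux (about 215 °C), Ar
Reagents that add atoms: ethyl (triphenylphosphoranylidene)acetate 17, CCOC(=O)C=P(c1ccccc1)(c1ccccc1)c1ccccc1
Why: Wittig olefination, thermal E/Z equilibration and lactonisation in boiling N,N-diethylaniline (Wittig lactonisation of a salicylaldehyde) close the pyranone of coumarin A, and the basic medium spares the acetals and the benzyl ether.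

Step 11
Reactants: 20 8-[4-(benzyloxy)-2,6-bis(methoxymethoxy)phenoxy]-7-methoxy-2H-chromen-2-one
Product: 21 8-[4-(benzyloxy)-2,6-dihydroxyphenoxy]-7-methoxy-2H-chromen-2-one
Conditions: conc. HCl (cat.), MeOH/THF, 45 °C
Reagents that add atoms: none
Why: Acid-catalysed transacetalisation to methanol removes both methoxymethyl groups, while the benzyl ether, diaryl ether, methyl ether and lactone are stable to dilute methanolic HCl.

Step 12
Reactants: 21 8-[4-(benzyloxy)-2,6-dihydroxyphenoxy]-7-methoxy-2H-chromen-2-one; 22 ethyl propiolate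
Product: 24 5-(benzyloxy)-7-hydroxy-8-[(7-methoxy-2-oxo-2H-chromen-8-yl)oxy]-2H-chromen-2-one, via Z-cinnamate 23 (not isolated)
Conditions: 22 (1.3 equiv), Pd(OAc)2 (5 mol %), CF3CO2H/CH2Cl2 (1:4), 0 °C to rt
Reagents that add atoms: ethyl propiolate 22, C#CC(=O)OCC
Why: Pd(OAc)2/CF3CO2H-mediated hydroarylation of the propiolate (Fujiwara- or Pechmann-type coumarin annulation) lets the phloroglucinol-type ring attack through C4 (equivalent to C6 by symmetry), trans addition gives Z-cinnamate 23, and the one free neighbouring hydroxyl lactonises because the other flank is blocked as the benzyl ether.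

Step 13
Reactants: 24 5-(benzyloxy)-7-hydroxy-8-[(7-methoxy-2-oxo-2H-chromen-8-yl)oxy]-2H-chromen-2-one
Product: 25 5,7-dihydroxy-8-[(7-methoxy-2-oxo-2H-chromen-8-yl)oxy]-2H-chromen-2-one (CNP0305396.0)
Conditions: BCl3 (4 equiv), C6HMe5 (5 equiv), CH2Cl2, −78 to −40 °C; then H2O
Reagents that add atoms: none
Why: Lewis acid debenzylation with BCl3 and pentamethylbenzene as a non-basic benzyl cation trap (Friedel–Crafts capture) should cleave the benzyl ether at low temperature without reducing the pyranone double bonds, as hydrogenolysis would, and without cleaving the aryl methyl ether.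

**Compound list**

1 | 2,4,6-trihydroxybenzaldehyde | O=Cc1c(O)cc(O)cc1O | starting material
2 | 4-(benzyloxy)-2,6-dihydroxybenzaldehyde | O=Cc1c(O)cc(OCc2ccccc2)cc1O | intermediate
3 | 4-(benzyloxy)-2,6-bis(methoxymethoxy)benzaldehyde | O=Cc1c(OCOC)cc(OCc2ccccc2)cc1OCOC | intermediate
4 | 4-(benzyloxy)-2,6-bis(methoxymethoxy)phenyl formate | O=COc1c(OCOC)cc(OCc2ccccc2)cc1OCOC | intermediate (not isolated)
5 | 4-(benzyloxy)-2,6-bis(methoxymethoxy)phenol | Oc1c(OCOC)cc(OCc2ccccc2)cc1OCOC | intermediate
6 | methyl 2-chloro-3-oxobutanoate (racemic) | COC(=O)C(Cl)C(C)=O | starting material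
7 | methyl 2-[4-(benzyloxy)-2,6-bis(methoxymethoxy)phenoxy]-3-oxobutanoate (racemic, keto form) | COC(=O)C(Oc1c(OCOC)cc(OCc2ccccc2)cc1OCOC)C(C)=O | intermediate
8 | methyl (2Z)-2-[4-(benzyloxy)-2,6-bis(methoxymethoxy)phenoxy]-3-methoxybut-2-enoate | COC(=O)/C(Oc1c(OCOC)cc(OCc2ccccc2)cc1OCOC)=C(\C)OC | intermediate
9 | lithium (1Z)-2-[4-(benzyloxy)-2,6-bis(methoxymethoxy)phenoxy]-1,3-dimethoxybuta-1,3-dien-1-olate | [Li+].[O-]/C(OC)=C(/Oc1c(OCOC)cc(OCc2ccccc2)cc1OCOC)C(OC)=C | intermediate (not isolated)
10 | {[(1E)-2-[4-(benzyloxy)-2,6-bis(methoxymethoxy)phenoxy]-1,3-dimethoxybuta-1,3-dien-1-yl]oxy}(trimethyl)silane | C[Si](C)(C)O/C(OC)=C(/Oc1c(OCOC)cc(OCc2ccccc2)cc1OCOC)C(OC)=C | intermediate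
11 | methyl propiolate (methyl prop-2-ynoate) | C#CC(=O)OC | starting material
12 | methyl 5-[4-(benzyloxy)-2,6-bis(methoxymethoxy)phenoxy]-4,6-dimethoxy-6-[(trimethylsilyl)oxy]cyclohexa-1,4-diene-1-carboxylate (racemic) | COC(=O)C1=CCC(OC)=C(Oc2c(OCOC)cc(OCc3ccccc3)cc2OCOC)C1(OC)O[Si](C)(C)C | intermediate (not isolated)
13 | methyl 3-[4-(benzyloxy)-2,6-bis(methoxymethoxy)phenoxy]-4-methoxy-2-[(trimethylsilyl)oxy]benzoate | COC(=O)c1ccc(OC)c(Oc2c(OCOC)cc(OCc3ccccc3)cc2OCOC)c1O[Si](C)(C)C | intermediate (not isolated)
14 | methyl 3-[4-(benzyloxy)-2,6-bis(methoxymethoxy)phenoxy]-2-hydroxy-4-methoxybenzoate | COC(=O)c1ccc(OC)c(Oc2c(OCOC)cc(OCc3ccccc3)cc2OCOC)c1O | intermediate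
15 | 6-[4-(benzyloxy)-2,6-bis(methoxymethoxy)phenoxy]-2-(hydroxymethyl)-5-methoxyphenol | OCc1ccc(OC)c(Oc2c(OCOC)cc(OCc3ccccc3)cc2OCOC)c1O | intermediate
16 | 3-[4-(benzyloxy)-2,6-bis(methoxymethoxy)phenoxy]-2-hydroxy-4-methoxybenzaldehyde | O=Cc1ccc(OC)c(Oc2c(OCOC)cc(OCc3ccccc3)cc2OCOC)c1O | intermediate
17 | ethyl (triphenylphosphoranylidene)acetate | CCOC(=O)C=P(c1ccccc1)(c1ccccc1)c1ccccc1 | starting material
18 | ethyl (2E)-3-{3-[4-(benzyloxy)-2,6-bis(methoxymethoxy)phenoxy]-2-hydroxy-4-methoxyphenyl}prop-2-enoate | CCOC(=O)/C=C/c1ccc(OC)c(Oc2c(OCOC)cc(OCc3ccccc3)cc2OCOC)c1O | intermediate (not isolated)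
19 | ethyl (2Z)-3-{3-[4-(benzyloxy)-2,6-bis(methoxymethoxy)phenoxy]-2-hydroxy-4-methoxyphenyl}prop-2-enoate | CCOC(=O)/C=C\c1ccc(OC)c(Oc2c(OCOC)cc(OCc3ccccc3)cc2OCOC)c1O | intermediate (not isolated)
20 | 8-[4-(benzyloxy)-2,6-bis(methoxymethoxy)phenoxy]-7-methoxy-2H-chromen-2-one | COc1ccc2ccc(=O)oc2c1Oc1c(OCOC)cc(OCc2ccccc2)cc1OCOC | intermediate
21 | 8-[4-(benzyloxy)-2,6-dihydroxyphenoxy]-7-methoxy-2H-chromen-2-one | COc1ccc2ccc(=O)oc2c1Oc1c(O)cc(OCc2ccccc2)cc1O | intermediate
22 | ethyl propiolate (ethyl prop-2-ynoate) | C#CC(=O)OCC | starting material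
23 | ethyl (2Z)-3-{6-(benzyloxy)-2,4-dihydroxy-3-[(7-methoxy-2-oxo-2H-chromen-8-yl)oxy]phenyl}prop-2-enoate | CCOC(=O)/C=C\c1c(O)c(Oc2c(OC)ccc3ccc(=O)oc23)c(O)cc1OCc1ccccc1 | intermediate (not isolated)
24 | 5-(benzyloxy)-7-hydroxy-8-[(7-methoxy-2-oxo-2H-chromen-8-yl)oxy]-2H-chromen-2-one | COc1ccc2ccc(=O)oc2c1Oc1c(O)cc(OCc2ccccc2)c2ccc(=O)oc12 | intermediate
25 | 5,7-dihydroxy-8-[(7-methoxy-2-oxo-2H-chromen-8-yl)oxy]-2H-chromen-2-one | COc1ccc2ccc(=O)oc2c1Oc1c(O)cc(O)c2ccc(=O)oc12 | target

**Step count**

Total steps: 13. Longest linear sequence: 13 steps (1 to 25).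

**Steps most likely to fail**

Step 7 (Diels–Alder aromatisation). The crowded, moisture-sensitive diene may add too slowly, so that protodesilylation back to enoate 8 and oligomerisation of the propiolate outrun the cycloaddition. Aromatisation may also run partly by loss of silanol, giving the 2-methoxy ester in place of the phenol. The fallback gives up building ring A and makes the diaryl ether by Ullmann coupling; it sets out from phenol 5 and comes back to the route at coumarin 20. Commercial 7-hydroxycoumarin would be iodinated at C8 with I2/KI in aqueous NH3 to 7-hydroxy-8-iodo-2H-chromen-2-one F1, which MeI and K2CO3 in acetone would convert to 8-iodo-7-methoxy-2H-chromen-2-one F2. Copper-catalysed coupling of F2 with 5 (CuI, pyridine-2-carboxylic acid, K3PO4, DMSO, 100 °C) would then give 20 directly.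

Step 12 (propiolate annulation). Acid-promoted loss or oxygen-to-carbon migration of the benzyl group on the phloroglucinol-type ring, or a second annulation at C6 and the 7-hydroxyl, would remove the regiochemical control that the benzyl ether provides. The fallback separates C–C bond formation from lactonisation; it sets out from resorcinol 21 and comes back at coumarin 24. Vilsmeier–Haack formylation (POCl3, DMF, MeCN, 0 °C to rt) would give N-({6-(benzyloxy)-2,4-dihydroxy-3-[(7-methoxy-2-oxo-2H-chromen-8-yl)oxy]phenyl}methylidene)-N-methylmethanaminium chloride F3, which aqueous hydrolysis would convert to 6-(benzyloxy)-2,4-dihydroxy-3-[(7-methoxy-2-oxo-2H-chromen-8-yl)oxy]benzaldehyde F4. Wittig lactonisation of F4 with ylide 17 in boiling PhNEt2 would pass through ethyl (2E)-3-{6-(benzyloxy)-2,4-dihydroxy-3-[(7-methoxy-2-oxo-2H-chromen-8-yl)oxy]phenyl}prop-2-enoate F5 and Z-cinnamate 23 to 24; only the hydroxyl ortho to the formyl group can close, since the other ortho position carries the benzyl ether.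

Step 4 (aryloxylation of the chloro keto ester). The very electron-rich, doubly ortho-substituted phenoxide may be oxidised, or may attack chlorine (halophilic reduction of 6) in place of substitution at the hindered carbon, and the product enolate may be alkylated by a second molecule of 6. The fallback replaces the SN2 step by a carbenoid O–H insertion; it sets out from phenol 5 and comes back at keto ester 7. Regitz diazo transfer to methyl acetoacetate (4-acetamidobenzenesulfonyl azide, Et3N, MeCN) would give methyl 2-diazo-3-oxobutanoate F6, and Rh2(OAc)4 (1 mol %) in CH2Cl2 at reflux with 5 would insert the carbenoid into the phenol O–H bond to give 7.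

**Further compounds**

F1 | step 7 | 7-hydroxy-8-iodo-2H-chromen-2-one | Oc1ccc2ccc(=O)oc2c1I
F2 | step 7 | 8-iodo-7-methoxy-2H-chromen-2-one | COc1ccc2ccc(=O)oc2c1I
F3 | step 12 | N-({6-(benzyloxy)-2,4-dihydroxy-3-[(7-methoxy-2-oxo-2H-chromen-8-yl)oxy]phenyl}methylidene)-N-methylmethanaminium chloride | C[N+](C)=Cc1c(O)c(Oc2c(OC)ccc3ccc(=O)oc23)c(O)cc1OCc1ccccc1.[Cl-]
F4 | step 12 | 6-(benzyloxy)-2,4-dihydroxy-3-[(7-methoxy-2-oxo-2H-chromen-8-yl)oxy]benzaldehyde | O=Cc1c(O)c(Oc2c(OC)ccc3ccc(=O)oc23)c(O)cc1OCc1ccccc1
F5 | step 12 | ethyl (2E)-3-{6-(benzyloxy)-2,4-dihydroxy-3-[(7-methoxy-2-oxo-2H-chromen-8-yl)oxy]phenyl}prop-2-enoate | CCOC(=O)/C=C/c1c(O)c(Oc2c(OC)ccc3ccc(=O)oc23)c(O)cc1OCc1ccccc1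
F6 | step 4 | methyl 2-diazo-3-oxobutanoate | COC(=O)C(=[N+]=[N-])C(C)=O
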